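(All runs stem from a simulated flask with made-up constants, noise included.)

Raising the charge from 0.99 M to 1.7 M left a spread of 1.4 percentage points in target at 8.00 min across the runs, against a scatter of 1 point, while time took the elm run from 8.9% at 3.00 min to 33.2% at 8.00 min. So you should reckon with time first, remembering that Monday's charge lies above those tried.

| flask | substrate | remark | time |
|---|---|---|---|
| elm | 0.99 M | run made earlier |  |
| maple | 1.4 M | run made earlier |  |
| birch | 1.7 M | run made earlier |  |
| Monday's | 2.0 M |  | 20 min |
| Saturday's | 1.2 M |  | 12 min |

| run | time / min | target / % | substrate / % |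
|---|---|---|---|
| elm | 1.50 | 3.7 | 58.2 |
| elm | 3.00 | 8.9 | 35.3 |
| elm | 5.00 | 19.4 | 15.8 |
| elm | 6.00 | 25.8 | 11.3 |
| elm | 8.00 | 33.2 | 4.1 |
| maple | 0.667 | 0 | 75.5 |
| maple | 1.33 | 1.1 | 60.9 |
| maple | 2.50 | 6.9 | 41.4 |
| maple | 4.00 | 15.6 | 24.2 |
| maple | 8.00 | 31.8 | 4.0 |
| birch | 0.833 | 2.2 | 71.3 |
| birch | 2.00 | 5.6 | 48.2 |
| birch | 4.00 | 13.9 | 21.7 |
| birch | 6.00 | 23.9 | 9.2 |
| birch | 8.00 | 32.4 | 3.9 |

(standard deviation of a reading: 1 percentage point)

- the winner by amount of target, in percent of the substrate charged; "neither" if no more than 2 percentage points parts them (Monday's / Saturday's / neither)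
- how much target is there at the end, in percent of the substrate charged: Monday's
- how much target is there at the end, in percent of the substrate charged: Saturday's

- what was read earlier has a scatter of 1 percentage point, one standard deviation

At 8.00 min the runs hold on average 32.5% of the charge as target and a pool of 63.5% that is neither substrate nor target. In the elm and birch runs, between 6.00 min and 8.00 min, target gains a fraction 0.0398 min⁻¹ of the charge. Pool over slope gives the emptying time, 16.0 min, how long the pool would feed target at that slope.

Now take two extremes. If the whole pool feeds target and shrinks exponentially with that time, Monday's reaches 66.0% and Saturday's 46.5%. If a third of it feeds target at the same slope, which is my own low guess, the emptying time is 5.33 min, and they reach 51.4% and 43.6%.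

The elm run's slope read 0.0563 min⁻¹ from 3.00 min to 6.00 min, then 0.0370 min⁻¹ up to 8.00 min, while its pool read 62.9% at 6.00 min and 62.7% at 8.00 min, so the first extreme looks generous. Saturday's remaining 4.00 min is shorter than the emptying time, so its two extremes lie 2.9 points apart, less than Monday's 15 points. I take the middles, 58.7% for Monday's and 45.0% for Saturday's. Even Monday's low end beats Saturday's high end by 4.9 points, more than the margin.

The forecast named Monday's, with 57% (44% to 73%) and 45% (40% to 50%), saying “Monday's ends higher in both pictures”.

The flask gives 54.6% for Monday's and 45.5% for Saturday's, so Monday's wins.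

    substrate ⇌ intermediate A (K = 0.384, k = 0.0102 s⁻¹)
    intermediate B ⇌ intermediate C (K = 0.751, k = 0.00726 s⁻¹)
    intermediate A → intermediate B (k = 0.0298 s⁻¹)
    substrate + intermediate C → side product (k = 0.00844 L mol⁻¹ s⁻¹)
    intermediate B → target (k = 0.00288 s⁻¹)

Monday's holds 32.4% as side product at 10.0 min and 33.3% at 20.0 min. Take the latter out of the pool, and the emptying time falls to 7.59 min and the reckoning gives 56.4%. Charged with 0.50 M instead, the same flask has 13.4% side product, so its emptying time is 12.6 min and the reckoning gives 63.2%. The computed value is 69.0%.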